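The route rests on disconnecting the C4-C4a bond of ring C. A (Z)-β-aryloxycinnamic acid, built by adding an acetophenone-derived phenoxide to an arylpropiolate (O1-C2 bond) and released from its tert-butyl ester in the flask, is activated and acylates its own ring A, closing the pyranone in one operation. The closure exploits C4a: it lies between the O1-bearing C8a and the O5-bearing C5 and para to the methoxy-bearing C7, so it is the most nucleophilic and the only reachable ring A carbon. The acetyl group, meta to C4a, is not used in ring construction, lands on C8 and later becomes the 8-acetate by oxygen insertion.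

Key step: step 5

Remark: flavone numbering (O1, C2 to C8a, primes for ring B) is used throughout. Compounds 7-9 are drawn as the Z isomers expected from anti addition, and any E isomer would be carried along because acid interconverts the two forms.

Step 1
Reactants: 1 2',4'-dihydroxy-6'-methoxyacetophenone
Product: 2 4'-benzyloxy-2'-hydroxy-6'-methoxyacetophenone
Conditions: BnBr (1.05 equiv), K2CO3 (1.1 equiv), acetone, reflux
Reagents that add atoms: benzyl bromide, BrCc1ccccc1
Why: Williamson etherification in which the free and more acidic 4'-hydroxyl (para to the ketone) reacts, while the 2'-hydroxyl is held in a hydrogen bond to the acetyl oxygen and stays untouched by one equivalent of halide.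

Step 2
Reactants: 3 3,4-bis(benzyloxy)benzaldehyde
Product: 4 1,2-bis(benzyloxy)-4-(2,2-dibromoethenyl)benzene
Conditions: CBr4 (1.5 equiv), PPh3 (3 equiv), CH2Cl2, 0 °C
Reagents that add atoms: carbon tetrabromide, BrC(Br)(Br)Br
Why: First stage of the Corey-Fuchs homologation, in which the dibromomethylene ylide formed from CBr4 and PPh3 olefinates the non-enolisable aldehyde in a Wittig reaction that leaves aryl benzyl ethers alone.

Step 3
Reactants: 4 1,2-bis(benzyloxy)-4-(2,2-dibromoethenyl)benzene
Product: 6 tert-butyl 3-[3,4-bis(benzyloxy)phenyl]propiolate, via lithium acetylide 5 (not isolated)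
Conditions: n-BuLi (2.1 equiv), THF, −78 °C; then Boc2O (1.2 equiv), −78 °C → rt; aq NH4Cl
Reagents that add atoms: di-tert-butyl dicarbonate, CC(C)(C)OC(=O)OC(=O)OC(C)(C)C
Why: Second stage of the Corey-Fuchs homologation, in which two equivalents of n-BuLi bring about elimination and bromine-lithium exchange to give acetylide 5, whose C-acylation by Boc2O is a known direct entry to tert-butyl alkynoates, and at −78 °C the benzyl ethers are not metallated.

Step 4
Reactants: 2 4'-benzyloxy-2'-hydroxy-6'-methoxyacetophenone; 6 tert-butyl 3-[3,4-bis(benzyloxy)phenyl]propiolate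
Product: 7 tert-butyl (Z)-3-(2-acetyl-5-benzyloxy-3-methoxyphenoxy)-3-[3,4-bis(benzyloxy)phenyl]acrylate
Conditions: 2 (1.2 equiv), Cs2CO3 (0.3 equiv), DMF, 60 °C
Reagents that add atoms: none
Why: Base-catalysed oxa-Michael addition of a phenoxide to an arylpropiolate (opening stage of the Ruhemann flavone synthesis), in which anti protonation of the allenolate places aryloxy and ester groups cis (Z), the substoichiometric base and surplus phenol 2 buffer the medium so that the allenolate is protonated before it can add to the neighbouring ketone and the methyl ketone is not enolised, and the tert-butyl ester resists attack by phenoxide.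

Step 5
Reactants: 7 tert-butyl (Z)-3-(2-acetyl-5-benzyloxy-3-methoxyphenoxy)-3-[3,4-bis(benzyloxy)phenyl]acrylate
Product: 10 8-acetyl-5-benzyloxy-3',4'-bis(benzyloxy)-7-methoxyflavone, via carboxylic acid 8 (not isolated), via mixed trifluoroacetic anhydride 9 (not isolated)
Conditions: TFA (10 equiv), TFAA (3 equiv), dry CH2Cl2, 0 °C → rt
Reagents that add atoms: none
Why: TFA cleaves the tert-butyl ester by loss of isobutene to give acid 8, which the TFAA already present captures at once as mixed anhydride 9, an acylium-type electrophile stabilised by the β-oxygen, so that 8 has little time to hydrolyse or decarboxylate. The ring A carbon ortho to the enol ether oxygen attacks the acyl carbon and rearomatises by loss of a proton, forming C4-C4a; this is an intramolecular Friedel-Crafts acylation, the closing stage of the Ruhemann flavone synthesis from β-aryloxycinnamic acids, and its nearest mild relative is the TFAA closure of 2-aryloxybenzoic acids to xanthones. Ring C closes as a six-membered ring, 6-exo-trig at the acyl carbon, by electrophilic aromatic substitution. No stereocentre is formed, and the alkene geometry is not decisive because protonation at the α-carbon gives an oxocarbenium ion through which E and Z forms interconvert, with only the Z form able to close. Site selectivity comes from the substrate: the attacking carbon is ortho to two oxygens and para to the methoxy group, the acetyl group is meta to it and twisted out of conjugation by its two neighbours, the other free ring A carbon is para to the ether oxygen and out of reach, and attack by ring B would need the E form and a strained five-membered indenone. Anhydrous TFA/TFAA at or below room temperature should spare the benzyl ethers, the methyl ketone and the enol ether, which strong Lewis acids or hot polyphosphoric acid would not.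

Step 6
Reactants: 10 8-acetyl-5-benzyloxy-3',4'-bis(benzyloxy)-7-methoxyflavone
Product: 11 8-acetoxy-5-benzyloxy-3',4'-bis(benzyloxy)-7-methoxyflavone
Conditions: mCPBA (2.5 equiv), TFA (1 equiv), CH2Cl2, 0 °C → rt, dark
Reagents that add atoms: 3-chloroperbenzoic acid, OOC(=O)c1cccc(Cl)c1
Why: Baeyer-Villiger oxidation in which the out-of-plane acetyl group behaves as a reactive unconjugated ketone and C8, ortho to O1 and O7 and para to O5, migrates far better than methyl, while the electron-poor C2-C3 bond and the benzyl ethers are not attacked by the peracid.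

Step 7
Reactants: 11 8-acetoxy-5-benzyloxy-3',4'-bis(benzyloxy)-7-methoxyflavone
Product: 13 8-acetoxy-5-benzyloxy-3',4'-bis(benzyloxy)-3-hydroxy-7-methoxyflavone, via flavone 2,3-epoxide 12 (not isolated)
Conditions: DMDO (acetone solution, 3-4 equiv), CH2Cl2, 0 °C → rt; evaporate; then p-TsOH·H2O (cat.), CH2Cl2, rt
Reagents that add atoms: dimethyldioxirane, CC1(C)OO1
Why: Dioxirane epoxidation of the flavone C2-C3 bond followed by acid-catalysed opening at C2 (cation stabilised by O1 and ring B) and loss of H3, the known neutral flavone-to-flavonol conversion, in which the two racemic epoxide centres vanish again, the surplus oxidant is evaporated before the acid is added so that the flavonol is not over-oxidised, and the aryl acetate never meets base.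

Step 8
Reactants: 13 8-acetoxy-5-benzyloxy-3',4'-bis(benzyloxy)-3-hydroxy-7-methoxyflavone
Product: 14 gossypetin 7-methyl ether 8-acetate
Conditions: H2 (1 atm), 10% Pd/C, EtOAc-THF, rt
Reagents that add atoms: none
Why: Catalytic hydrogenolysis of the three aryl benzyl ethers in a neutral, alcohol-free medium, which leaves the aryl acetate and the conjugated C2-C3 bond intact, and the acetyl group cannot migrate because O8 has only the methylated O7 and the ring oxygen O1 as neighbours.

Compound list
1 | 2',4'-dihydroxy-6'-methoxyacetophenone | COc1cc(O)cc(O)c1C(C)=O | starting material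
2 | 4'-benzyloxy-2'-hydroxy-6'-methoxyacetophenone | COc1cc(OCc2ccccc2)cc(O)c1C(C)=O | intermediate
3 | 3,4-bis(benzyloxy)benzaldehyde | O=Cc1ccc(OCc2ccccc2)c(OCc2ccccc2)c1 | starting material
4 | 1,2-bis(benzyloxy)-4-(2,2-dibromoethenyl)benzene | BrC(Br)=Cc1ccc(OCc2ccccc2)c(OCc2ccccc2)c1 | intermediate
5 | lithium [3,4-bis(benzyloxy)phenyl]acetylide | [Li]C#Cc1ccc(OCc2ccccc2)c(OCc2ccccc2)c1 | intermediate
6 | tert-butyl 3-[3,4-bis(benzyloxy)phenyl]propiolate | CC(C)(C)OC(=O)C#Cc1ccc(OCc2ccccc2)c(OCc2ccccc2)c1 | intermediate
7 | tert-butyl (Z)-3-(2-acetyl-5-benzyloxy-3-methoxyphenoxy)-3-[3,4-bis(benzyloxy)phenyl]acrylate | CC(C)(C)OC(=O)/C=C(\Oc1cc(OCc2ccccc2)cc(OC)c1C(C)=O)c1ccc(OCc2ccccc2)c(OCc2ccccc2)c1 | intermediate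
8 | (Z)-3-(2-acetyl-5-benzyloxy-3-methoxyphenoxy)-3-[3,4-bis(benzyloxy)phenyl]acrylic acid | OC(=O)/C=C(\Oc1cc(OCc2ccccc2)cc(OC)c1C(C)=O)c1ccc(OCc2ccccc2)c(OCc2ccccc2)c1 | intermediate
9 | (Z)-3-(2-acetyl-5-benzyloxy-3-methoxyphenoxy)-3-[3,4-bis(benzyloxy)phenyl]acrylic trifluoroacetic anhydride | O=C(OC(=O)C(F)(F)F)/C=C(\Oc1cc(OCc2ccccc2)cc(OC)c1C(C)=O)c1ccc(OCc2ccccc2)c(OCc2ccccc2)c1 | intermediate
10 | 8-acetyl-5-benzyloxy-3',4'-bis(benzyloxy)-7-methoxyflavone | COc1cc(OCc2ccccc2)c2c(=O)cc(-c3ccc(OCc4ccccc4)c(OCc4ccccc4)c3)oc2c1C(C)=O | intermediate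
11 | 8-acetoxy-5-benzyloxy-3',4'-bis(benzyloxy)-7-methoxyflavone | COc1cc(OCc2ccccc2)c2c(=O)cc(-c3ccc(OCc4ccccc4)c(OCc4ccccc4)c3)oc2c1OC(C)=O | intermediate
12 | 8-acetoxy-5-benzyloxy-3',4'-bis(benzyloxy)-7-methoxyflavone 2,3-epoxide (cis-fused oxirane, racemic, one enantiomer drawn) | COc1cc(OCc2ccccc2)c2c(c1OC(C)=O)O[C@@]1(c3ccc(OCc4ccccc4)c(OCc4ccccc4)c3)O[C@H]1C2=O | intermediate
13 | 8-acetoxy-5-benzyloxy-3',4'-bis(benzyloxy)-3-hydroxy-7-methoxyflavone | COc1cc(OCc2ccccc2)c2c(=O)c(O)c(-c3ccc(OCc4ccccc4)c(OCc4ccccc4)c3)oc2c1OC(C)=O | intermediate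
14 | gossypetin 7-methyl ether 8-acetate (8-acetoxy-3,5,3',4'-tetrahydroxy-7-methoxyflavone, no stereocentre) | COc1cc(O)c2c(=O)c(O)c(-c3ccc(O)c(O)c3)oc2c1OC(C)=O | target

Total step count: 8. Longest linear sequence: 7 steps (3 → 4 → 6 → 7 → 10 → 11 → 13 → 14).

Steps most likely to fail

Step 4.
- What may go wrong: the chelated, acyl-deactivated phenoxide may add too slowly to an alkynoate whose β-carbon is deactivated by the donor-substituted ring B. Forcing the reaction with heat invites closure of the allenolate onto the neighbouring ketone, or enolisation of the methyl ketone followed by attack on the new enol ether.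
- Fallback: the acceptor is strengthened instead of the temperature being raised. Setting out from dibromoalkene 4, acetylide 5 is quenched with DMF in place of Boc2O to give 3-[3,4-bis(benzyloxy)phenyl]prop-2-ynal F1. This much stronger acceptor should take up phenol 2 at room temperature under catalytic Et3N in MeCN to give (Z)-3-(2-acetyl-5-benzyloxy-3-methoxyphenoxy)-3-[3,4-bis(benzyloxy)phenyl]prop-2-enal F2. Pinnick oxidation (NaClO2, NaH2PO4, 2-methyl-2-butene, t-BuOH-H2O) then gives acid 8, where the route is rejoined at the TFAA stage of step 5.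

Step 5.
- What may go wrong: the donor-stabilised acyl species may be too weak an electrophile for a ring that carries an acetyl group. While it waits, cleavage of the enol ether by traces of water, decarboxylation of the protonated acid, or acid-induced loss or migration of benzyl groups may take over.
- Fallback: the same C4-C4a bond is made with palladium and carbon monoxide. Setting out from phenol 2, iodination ortho to the free hydroxyl (NIS, cat. TFA, MeCN, 0 °C) gives 4'-benzyloxy-2'-hydroxy-3'-iodo-6'-methoxyacetophenone F3. Setting out from dibromoalkene 4, acetylide 5 is quenched with water to give 1,2-bis(benzyloxy)-4-ethynylbenzene F4. Carbonylative Sonogashira coupling of the two (PdCl2(PPh3)2, CO 1 atm, Et2NH, 60 °C) gives 1-(3-acetyl-6-benzyloxy-2-hydroxy-4-methoxyphenyl)-3-[3,4-bis(benzyloxy)phenyl]prop-2-yn-1-one F5. This closes in the same flask by 6-endo conjugate addition of the phenol and returns to the route at flavone 10.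

Step 6.
- What may go wrong: peracid addition to the doubly flanked ketone may be sluggish, and migration may be slowed because ring A is now part of an electron-withdrawing chromone. Forcing conditions would then bring on oxidation of the electron-rich ring B.
- Fallback: oxygen insertion is moved ahead of ring closure. Setting out from ester 7, whose ring A is not yet tied into a chromone, mCPBA/NaHCO3 in CH2Cl2 should give tert-butyl (Z)-3-(2-acetoxy-5-benzyloxy-3-methoxyphenoxy)-3-[3,4-bis(benzyloxy)phenyl]acrylate F6. TFA/TFAA in CH2Cl2 then leads through (Z)-3-(2-acetoxy-5-benzyloxy-3-methoxyphenoxy)-3-[3,4-bis(benzyloxy)phenyl]acrylic acid F7 and its mixed trifluoroacetic anhydride F8 to 8-acetoxyflavone 11, where the route is rejoined. The acetoxy group tolerates the acidic closure and deactivates ring A less than the acetyl group does.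

Further compounds
F1 | step 4 | 3-[3,4-bis(benzyloxy)phenyl]prop-2-ynal | O=CC#Cc1ccc(OCc2ccccc2)c(OCc2ccccc2)c1
F2 | step 4 | (Z)-3-(2-acetyl-5-benzyloxy-3-methoxyphenoxy)-3-[3,4-bis(benzyloxy)phenyl]prop-2-enal | O=C/C=C(\Oc1cc(OCc2ccccc2)cc(OC)c1C(C)=O)c1ccc(OCc2ccccc2)c(OCc2ccccc2)c1
F3 | step 5 | 4'-benzyloxy-2'-hydroxy-3'-iodo-6'-methoxyacetophenone | COc1cc(OCc2ccccc2)c(I)c(O)c1C(C)=O
F4 | step 5 | 1,2-bis(benzyloxy)-4-ethynylbenzene | C#Cc1ccc(OCc2ccccc2)c(OCc2ccccc2)c1
F5 | step 5 | 1-(3-acetyl-6-benzyloxy-2-hydroxy-4-methoxyphenyl)-3-[3,4-bis(benzyloxy)phenyl]prop-2-yn-1-one | COc1cc(OCc2ccccc2)c(C(=O)C#Cc2ccc(OCc3ccccc3)c(OCc3ccccc3)c2)c(O)c1C(C)=O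
F6 | step 6 | tert-butyl (Z)-3-(2-acetoxy-5-benzyloxy-3-methoxyphenoxy)-3-[3,4-bis(benzyloxy)phenyl]acrylate | CC(C)(C)OC(=O)/C=C(\Oc1cc(OCc2ccccc2)cc(OC)c1OC(C)=O)c1ccc(OCc2ccccc2)c(OCc2ccccc2)c1
F7 | step 6 | (Z)-3-(2-acetoxy-5-benzyloxy-3-methoxyphenoxy)-3-[3,4-bis(benzyloxy)phenyl]acrylic acid | OC(=O)/C=C(\Oc1cc(OCc2ccccc2)cc(OC)c1OC(C)=O)c1ccc(OCc2ccccc2)c(OCc2ccccc2)c1
F8 | step 6 | (Z)-3-(2-acetoxy-5-benzyloxy-3-methoxyphenoxy)-3-[3,4-bis(benzyloxy)phenyl]acrylic trifluoroacetic anhydride | O=C(OC(=O)C(F)(F)F)/C=C(\Oc1cc(OCc2ccccc2)cc(OC)c1OC(C)=O)c1ccc(OCc2ccccc2)c(OCc2ccccc2)c1
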